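The tetrahydrofuran ring (O1, C2–C5) is opened at the C4–C5 bond. C5 is a bare methylene between O1 and C4, and C4 bears the benzylic carbon C7'; C5 can therefore enter as the formaldehyde carbon of a methoxymethyl ether and C4–C7' as an electron-rich styrene. In one operation, ionisation of the acetal and attack of the styrene on the O1=C5 oxocarbenium ion close the ring, and proton loss from the resulting C7' benzylic cation gives the 4-benzylidene tetrahydrofuran. The precursor is an open-chain, syn-aldol-derived homoallylic methoxymethyl ether with C2 and C3 already set and a pivalate on C9; C4 is set afterwards by hydrogenation.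

Key step: step 7

Remark on numbering: ring atoms are O1, C2 (aryl), C3 (bears C9H2–O), C4 (bears C7'), C5; Ar = 3,4-dimethoxyphenyl.

Remark on configuration: the branching carbon that becomes C3 is S in the aldol imide 10 but R once its acyl carbon is reduced to CH2O (a priority change, not an inversion), so the cyclisation precursor 14 is the (1S,2R)-type open chain, S at the carbinol carbon and R at the branching carbon.

Step 1
Reactants: 1 3,4-dimethoxybenzaldehyde; 2 (2-carboxyethyl)triphenylphosphonium bromide
Product: 4 (E)-4-(3,4-dimethoxyphenyl)but-3-enoic acid, via phosphonium ylide 3 (not isolated)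
Conditions: 2, NaN(SiMe3)2 (2.1 equiv), THF, −78 → 0 °C; then 1, −78 °C → rt; aq. HCl
Reagents that add atoms: none
Why: Wittig olefination with the carboxylate-bearing ylide formed by double deprotonation, which should favour the E alkene with aromatic aldehydes; any Z isomer is harmless because the alkene geometry is erased at the C7' cation in step 7.

Step 2
Reactants: 4 (E)-4-(3,4-dimethoxyphenyl)but-3-enoic acid; 5 (S)-4-benzyloxazolidin-2-one
Product: 7 (S)-4-benzyl-3-[(E)-4-(3,4-dimethoxyphenyl)but-3-enoyl]oxazolidin-2-one, via mixed anhydride 6 (not isolated)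
Conditions: pivaloyl chloride, Et3N, THF, −20 °C; then LiCl, 5, −20 °C → rt
Reagents that add atoms: none
Why: N-acylation of the oxazolidinone through the mixed pivalic anhydride under LiCl/Et3N activation, which needs no strong base and should leave the styrene-conjugated β,γ-alkene in place.

Step 3
Reactants: 7 (S)-4-benzyl-3-[(E)-4-(3,4-dimethoxyphenyl)but-3-enoyl]oxazolidin-2-one; 1 3,4-dimethoxybenzaldehyde
Product: 10 (S)-4-benzyl-3-[(2S,3E)-4-(3,4-dimethoxyphenyl)-2-[(S)-(3,4-dimethoxyphenyl)(hydroxy)methyl]but-3-enoyl]oxazolidin-2-one, via boron Z-enolate 8 (not isolated), via boron aldolate 9 (not isolated)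
Conditions: Bu2BOTf, i-Pr2NEt, CH2Cl2, −78 → 0 °C; then 1, −78 → 0 °C; pH 7 buffer, MeOH, 30% H2O2, 0 °C
Reagents that add atoms: none
Why: Evans syn-aldol reaction, in which the Z dibutylboron enolate reacts through a chair Zimmerman–Traxler transition state on the enolate face away from the benzyl group of the dipole-opposed auxiliary; this sets the future C2 (S) and the future C3 (S in the imide) in the syn relationship that becomes 2,3-trans in the ring.

Step 4
Reactants: 10 aldol imide
Product: 11 (1S,2R)-1-(3,4-dimethoxyphenyl)-2-[(E)-2-(3,4-dimethoxyphenyl)ethenyl]propane-1,3-diol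
Conditions: LiBH4, MeOH (1 equiv), THF, 0 °C
Reagents that add atoms: none
Why: Reductive cleavage of the imide by LiBH4 at the exocyclic acyl carbonyl, which releases the auxiliary and should leave the alkene and both stereocentres untouched; reducing before any base-mediated protection removes the acidic, doubly activated α-hydrogen early.

Step 5
Reactants: 11 diol
Product: 12 (2R,3E)-4-(3,4-dimethoxyphenyl)-2-[(S)-(3,4-dimethoxyphenyl)(hydroxy)methyl]but-3-en-1-yl pivalate
Conditions: pivaloyl chloride (1.05 equiv), pyridine, CH2Cl2, −20 → 0 °C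
Reagents that add atoms: pivaloyl chloride, CC(C)(C)C(=O)Cl
Why: Selective acylation of the primary alcohol by the bulky acid chloride, the secondary benzylic alcohol being much slower; an ester is chosen for C9 because it is inert to the Lewis acid of step 7 and, unlike an ether oxygen, should not add to a cation.

Step 6
Reactants: 12 mono-pivalate; 13 chloromethyl methyl ether
Product: 14 (2R,3E)-4-(3,4-dimethoxyphenyl)-2-[(S)-(3,4-dimethoxyphenyl)(methoxymethoxy)methyl]but-3-en-1-yl pivalate
Conditions: 13, i-Pr2NEt, Bu4NI (cat.), CH2Cl2, 0 °C → rt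
Reagents that add atoms: none
Why: Methoxymethyl ether formation by O-alkylation of the secondary alcohol with the α-chloro ether under amine base, which installs the formaldehyde carbon that becomes C5 without touching either stereocentre.

Step 7
Reactants: 14 methoxymethyl ether
Product: 17 [(2S,3R,4Z)-4-(3,4-dimethoxybenzylidene)-2-(3,4-dimethoxyphenyl)tetrahydrofuran-3-yl]methyl pivalate, via oxocarbenium ion 15 (not isolated), via benzylic cation 16 (not isolated)
Conditions: Me3SiOTf (1.3 equiv), 2,6-di-tert-butyl-4-methylpyridine (2 equiv), CH2Cl2 (0.01 M), −78 → −20 °C; then aq. NaHCO3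
Reagents that add atoms: none
Why: Me3SiOTf silylates the exposed methoxy oxygen of the mixed formaldehyde acetal and expels MeOSiMe3 to leave the O1=C5 oxocarbenium ion 15, whose carbon is attacked by C4 of the dimethoxystyrene to form the C4–C5 bond and the C7' benzylic cation 16, which then loses H4 to the hindered pyridine to give the conjugated benzylidene. The closest known reaction type is the oxonium-Prins cyclisation of homoallylic mixed acetals onto aryl alkenes, which gives five-membered cyclic ethers through benzylic cations. The single ring (O1, C2–C5) closes in a five-membered mode that is endo for the oxocarbenium ion (O1 and C5 both end up in the ring) and exo for the alkene (C7' stays outside). No stereocentre is created because C4 becomes trigonal; C2 and C3 pass through unchanged as long as neither becomes cationic, and the aryl of the benzylidene should settle on the C5 side away from the C3 arm, although either geometry serves step 8. Regioselectivity for the five- over the six-membered ring is secured by the para-methoxy-stabilised C7' cation, which only attack through C4 can produce. Proton loss should win over Friedel–Crafts capture by the C2 aryl ring because the triflate counter-ion is non-nucleophilic, the base is too hindered to bind the oxocarbenium ion yet can take up the proton, and the reaction is run at high dilution and low temperature.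

Step 8
Reactants: 17 benzylidene tetrahydrofuran
Product: 18 [(2S,3R,4R)-4-(3,4-dimethoxybenzyl)-2-(3,4-dimethoxyphenyl)tetrahydrofuran-3-yl]methyl pivalate
Conditions: H2 (1 atm), 5% Pd/C, Et3N (0.1 equiv), EtOAc, rt
Reagents that add atoms: none
Why: Heterogeneous catalytic hydrogenation should deliver both hydrogens to the C4=C7' bond from the face opposite the adjacent C3 pivaloyloxymethyl arm, placing the benzyl group cis to that arm (4R); the amine additive tempers the catalyst so that the benzylic C2–O1 bond is not hydrogenolysed.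

Step 9
Reactants: 18 saturated pivalate
Product: 19 [(2S,3R,4R)-4-(3,4-dimethoxybenzyl)-2-(3,4-dimethoxyphenyl)tetrahydrofuran-3-yl]methanol
Conditions: NaOMe, MeOH, 50 °C
Reagents that add atoms: none
Why: Base-catalysed transesterification (methanolysis) of the pivalate; the substrate has no base-sensitive group and no epimerisable centre.

Step 10
Reactants: 19 primary alcohol; 20 angelic acid, (Z)-2-methylbut-2-enoic acid
Product: 21 leoligin, [(2S,3R,4R)-4-(3,4-dimethoxybenzyl)-2-(3,4-dimethoxyphenyl)tetrahydrofuran-3-yl]methyl (Z)-2-methylbut-2-enoate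
Conditions: 20, PPh3, diisopropyl azodicarboxylate, THF, 0 °C → rt
Reagents that add atoms: none
Why: Mitsunobu esterification, in which the alcohol is activated and the angelate acts only as the nucleophile at the non-stereogenic C9, so no activated acyl species forms that could isomerise the Z double bond to the tiglate.

Compound list
1 | 3,4-dimethoxybenzaldehyde | COc1ccc(C=O)cc1OC | starting material
2 | (2-carboxyethyl)triphenylphosphonium bromide | OC(=O)CC[P+](c1ccccc1)(c1ccccc1)c1ccccc1.[Br-] | starting material
3 | sodium 3-(triphenylphosphoranylidene)propanoate (ylide carboxylate) | [Na+].[O-]C(=O)CC=P(c1ccccc1)(c1ccccc1)c1ccccc1 | intermediate (not isolated)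
4 | (E)-4-(3,4-dimethoxyphenyl)but-3-enoic acid | COc1ccc(/C=C/CC(=O)O)cc1OC | intermediate
5 | (S)-4-benzyloxazolidin-2-one | O=C1OC[C@H](Cc2ccccc2)N1 | starting material
6 | (E)-4-(3,4-dimethoxyphenyl)but-3-enoic pivalic anhydride | COc1ccc(/C=C/CC(=O)OC(=O)C(C)(C)C)cc1OC | intermediate (not isolated)
7 | (S)-4-benzyl-3-[(E)-4-(3,4-dimethoxyphenyl)but-3-enoyl]oxazolidin-2-one | COc1ccc(/C=C/CC(=O)N2C(=O)OC[C@@H]2Cc2ccccc2)cc1OC | intermediate
8 | (S)-4-benzyl-3-[(1Z,3E)-1-(dibutylboranyloxy)-4-(3,4-dimethoxyphenyl)buta-1,3-dien-1-yl]oxazolidin-2-one | CCCCB(CCCC)O/C(=C\C=C\c1ccc(OC)c(OC)c1)N1C(=O)OC[C@@H]1Cc1ccccc1 | intermediate (not isolated)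
9 | O-dibutylboranyl derivative of aldol imide 10 (boron aldolate) | CCCCB(CCCC)O[C@H](c1ccc(OC)c(OC)c1)[C@@H](C(=O)N1C(=O)OC[C@@H]1Cc1ccccc1)/C=C/c1ccc(OC)c(OC)c1 | intermediate (not isolated)
10 | (S)-4-benzyl-3-[(2S,3E)-4-(3,4-dimethoxyphenyl)-2-[(S)-(3,4-dimethoxyphenyl)(hydroxy)methyl]but-3-enoyl]oxazolidin-2-one | O[C@H](c1ccc(OC)c(OC)c1)[C@@H](C(=O)N1C(=O)OC[C@@H]1Cc1ccccc1)/C=C/c1ccc(OC)c(OC)c1 | intermediate
11 | (1S,2R)-1-(3,4-dimethoxyphenyl)-2-[(E)-2-(3,4-dimethoxyphenyl)ethenyl]propane-1,3-diol | O[C@H](c1ccc(OC)c(OC)c1)[C@@H](CO)/C=C/c1ccc(OC)c(OC)c1 | intermediate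
12 | (2R,3E)-4-(3,4-dimethoxyphenyl)-2-[(S)-(3,4-dimethoxyphenyl)(hydroxy)methyl]but-3-en-1-yl pivalate | O[C@H](c1ccc(OC)c(OC)c1)[C@@H](COC(=O)C(C)(C)C)/C=C/c1ccc(OC)c(OC)c1 | intermediate
13 | chloromethyl methyl ether | COCCl | starting material
14 | (2R,3E)-4-(3,4-dimethoxyphenyl)-2-[(S)-(3,4-dimethoxyphenyl)(methoxymethoxy)methyl]but-3-en-1-yl pivalate | COCO[C@H](c1ccc(OC)c(OC)c1)[C@@H](COC(=O)C(C)(C)C)/C=C/c1ccc(OC)c(OC)c1 | intermediate (key-step precursor)
15 | O1=C5 methylideneoxonium (oxocarbenium) triflate derived from 14 | C=[O+][C@H](c1ccc(OC)c(OC)c1)[C@@H](COC(=O)C(C)(C)C)/C=C/c1ccc(OC)c(OC)c1.[O-]S(=O)(=O)C(F)(F)F | intermediate (not isolated)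
16 | ring-closed C7' benzylic cation triflate (C4 configuration undefined) | CC(C)(C)C(=O)OC[C@H]1C([CH+]c2ccc(OC)c(OC)c2)CO[C@@H]1c1ccc(OC)c(OC)c1.[O-]S(=O)(=O)C(F)(F)F | intermediate (not isolated)
17 | [(2S,3R,4Z)-4-(3,4-dimethoxybenzylidene)-2-(3,4-dimethoxyphenyl)tetrahydrofuran-3-yl]methyl pivalate | CC(C)(C)C(=O)OC[C@H]1/C(=C/c2ccc(OC)c(OC)c2)CO[C@@H]1c1ccc(OC)c(OC)c1 | intermediate (key-step product)
18 | [(2S,3R,4R)-4-(3,4-dimethoxybenzyl)-2-(3,4-dimethoxyphenyl)tetrahydrofuran-3-yl]methyl pivalate | CC(C)(C)C(=O)OC[C@H]1[C@@H](Cc2ccc(OC)c(OC)c2)CO[C@@H]1c1ccc(OC)c(OC)c1 | intermediate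
19 | [(2S,3R,4R)-4-(3,4-dimethoxybenzyl)-2-(3,4-dimethoxyphenyl)tetrahydrofuran-3-yl]methanol | OC[C@H]1[C@@H](Cc2ccc(OC)c(OC)c2)CO[C@@H]1c1ccc(OC)c(OC)c1 | intermediate
20 | angelic acid, (Z)-2-methylbut-2-enoic acid | C/C=C(/C)C(=O)O | starting material
21 | leoligin | C/C=C(/C)C(=O)OC[C@H]1[C@@H](Cc2ccc(OC)c(OC)c2)CO[C@@H]1c1ccc(OC)c(OC)c1 | target

Total step count: 10. Longest linear sequence: 10 steps (1 and 2 to 21).

Steps most likely to fail

Step 7. The C7' cation may be captured by the activated C2 aryl ring (Friedel–Crafts) before it loses a proton. The oxocarbenium ion may also undergo a [3,3] shift toward the aryl-conjugated isomer (2-oxonia-Cope), or the electron-rich benzylic C2–O1 bond may ionise with loss of the C2 configuration. The fallback separates cation capture from alkene formation. It sets out from 14, which is treated with SnBr4 in CH2Cl2 at −78 °C so that bromide from the tin ate complex intercepts the benzylic cation at once. This should give the benzylic bromide [(2S,3R)-4-[bromo(3,4-dimethoxyphenyl)methyl]-2-(3,4-dimethoxyphenyl)tetrahydrofuran-3-yl]methyl pivalate F1 as a mixture at C4 and C7'. Dehydrobromination of F1 with 1,8-diazabicyclo[5.4.0]undec-7-ene in toluene at 60 °C removes H4, the only β-hydrogen, and comes back to the route at 17.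

Step 8. Facial selectivity may be poor because the C2 aryl group lies on the face from which hydrogen must arrive, and the benzylic C2–O1 bond may be hydrogenolysed. The fallback enlarges the shield on C9 before reduction. It sets out from 17, which is methanolysed (NaOMe, MeOH) to [(2S,3R,4Z)-4-(3,4-dimethoxybenzylidene)-2-(3,4-dimethoxyphenyl)tetrahydrofuran-3-yl]methanol F2. Silylation with tert-butyl(chloro)diphenylsilane and imidazole in DMF gives tert-butyl{[(2S,3R,4Z)-4-(3,4-dimethoxybenzylidene)-2-(3,4-dimethoxyphenyl)tetrahydrofuran-3-yl]methoxy}diphenylsilane F3. Hydrogenation over Rh/Al2O3 in EtOAc, a catalyst little given to C–O hydrogenolysis, should then give tert-butyl{[(2S,3R,4R)-4-(3,4-dimethoxybenzyl)-2-(3,4-dimethoxyphenyl)tetrahydrofuran-3-yl]methoxy}diphenylsilane F4. Desilylation with Bu4NF in THF comes back to the route at 19.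

Step 10. The angelate may isomerise from Z to E, or displacement at the β-branched C9 may be slow enough that the acid is consumed by the azodicarboxylate. The fallback activates the acid instead of the alcohol. It sets out from 20, which with 2,4,6-trichlorobenzoyl chloride and Et3N in toluene gives the mixed anhydride (Z)-2-methylbut-2-enoic 2,4,6-trichlorobenzoic anhydride F5 (Yamaguchi-type activation). Heating F5 with 19 in toluene at 80 °C without a nucleophilic amine catalyst comes back to the route at 21.

Further compounds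
F1 | step 7 | [(2S,3R)-4-[bromo(3,4-dimethoxyphenyl)methyl]-2-(3,4-dimethoxyphenyl)tetrahydrofuran-3-yl]methyl pivalate | CC(C)(C)C(=O)OC[C@H]1C(C(Br)c2ccc(OC)c(OC)c2)CO[C@@H]1c1ccc(OC)c(OC)c1
F2 | step 8 | [(2S,3R,4Z)-4-(3,4-dimethoxybenzylidene)-2-(3,4-dimethoxyphenyl)tetrahydrofuran-3-yl]methanol | OC[C@H]1/C(=C/c2ccc(OC)c(OC)c2)CO[C@@H]1c1ccc(OC)c(OC)c1
F3 | step 8 | tert-butyl{[(2S,3R,4Z)-4-(3,4-dimethoxybenzylidene)-2-(3,4-dimethoxyphenyl)tetrahydrofuran-3-yl]methoxy}diphenylsilane | CC(C)(C)[Si](OC[C@H]1/C(=C/c2ccc(OC)c(OC)c2)CO[C@@H]1c1ccc(OC)c(OC)c1)(c1ccccc1)c1ccccc1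
F4 | step 8 | tert-butyl{[(2S,3R,4R)-4-(3,4-dimethoxybenzyl)-2-(3,4-dimethoxyphenyl)tetrahydrofuran-3-yl]methoxy}diphenylsilane | CC(C)(C)[Si](OC[C@H]1[C@@H](Cc2ccc(OC)c(OC)c2)CO[C@@H]1c1ccc(OC)c(OC)c1)(c1ccccc1)c1ccccc1
F5 | step 10 | (Z)-2-methylbut-2-enoic 2,4,6-trichlorobenzoic anhydride | C/C=C(/C)C(=O)OC(=O)c1c(Cl)cc(Cl)cc1Cl
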